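4 answers are wanted: which flask ends richest in D, and the D in each of 3 flasks at 12 min.

| flask | Q | E | X | remark | time |
|---|---|---|---|---|---|
| birch | 0.12 M | 4 equiv | 0.024 M | run made earlier |  |
| cedar | 0.24 M | 4 equiv | 0.024 M | run made earlier |  |
| north-east | 0.12 M (fed, over 2.5 min) | 4.00 equiv | 0.0240 M | all else is in the flask from the start; the feed brings no volume worth counting | 12 min |
| north | 0.12 M | 4.00 equiv | 0.0240 M | everything together at the start | 12 min |
| north-west | 0.12 M | 4.00 equiv (fed, over 2.5 min) | 0.0240 M | all else is in the flask from the start; the feed brings no volume worth counting | 12 min |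

| run | time / min | D / % | G / % | Q / % |
|---|---|---|---|---|
| birch | 2.50 | 70.3 | 27.3 | 2.1 |
| birch | 5.00 | 70.4 | 28.0 | 1.3 |
| birch | 8.00 | 70.8 | 27.5 | 0 |
| birch | 10.0 | 71.0 | 27.4 | 0.7 |
| birch | 12.0 | 70.6 | 27.1 | 1.1 |
| cedar | 0.667 | 66.9 | 30.1 | 3.6 |
| cedar | 1.33 | 67.8 | 31.4 | 0.2 |
| cedar | 2.00 | 68.1 | 31.7 | 0 |
| cedar | 3.00 | 68.0 | 32.3 | 0 |
| cedar | 4.00 | 66.7 | 32.0 | 0.1 |

(each reading ± 0.5 percentage points)

* the flask with the highest amount of D, in percent of the Q charged ("all alike" if they lie within 1.5 percentage points) (north-east / north / north-west / all alike)
* final D, as a percentage of the Q charged, in north-east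
* final D, as a percentage of the Q charged, in north
* final D, as a percentage of the Q charged, in north-west

- a species is counted by the Q in it: one D counts as two

I write q and e for the fractions of their charges of Q and E still present. Birch reads Q at 2.1% after 2.50 min. On a second-order clock, where q is the reciprocal of one plus t/τ, that gives τ = 0.0536 min. Cedar gives 0.0249 min, about half, at double the charge, so I take Q to be meeting Q, which makes D. G then forms as q times e and D as q squared, so D per G follows q/e. My carried number is the split s, final D over final G in a batch at 4.00 equiv (a selectivity factor): 2.61 from birch. With the Q charge held, it scales inversely with the E charge. North repeats birch, so I expect D near birch's own 70.6% at 12.0 min.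

In north-west e climbs as t/tf while q falls as τ/t, so q/e reaches one at q = 14.6%. I send the Q above that to D and split the rest as in birch, giving D near 95.9%. North-east, with e frozen at one, holds the same q under the feed, which gives D near 27.6%. That link is weak: birch reads Q at 1.3% after 5.00 min and 1.1% after 12.0 min, hardly falling, so I take E to fade by itself within about 2.5 min. Reforged, the fed Q meets fading E, q/e stays near one, and I commit north-east to about north's D.

The forecast says north-west, with 62%, 70.7% and 77% for north-east, north and north-west: “Feeding Q keeps Q low against full E”. We agree on the flask and on north, and differ on the other two numbers.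

The flask gives north-west, with 75.4%, 70.9% and 91.1%.

    Q + E → G (k = 0.0580 /M/s)
    2 Q → D (k = 0.610 /M/s)
    E + X → L (k = 0.800 /M/s)
    E → J (k = 0.0130 /s)
    G → Z (k = 4.10 × 10⁻⁵ /s)

North-east ends with D over G at 3.28, which on s means an effective q/e of 1.26. At the end of its feed, 2.50 min, that flask holds Q at 20.0% and E at 11.5%. The neighbouring flask is north with 16.0 equiv of E, so s becomes 0.651 and, if I count D and G as the whole charge, D should be 39.4%. That neighbour ends with 37.8% D.

The earlier runs and the new flask were computed with made-up constants.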